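## Retrosynthetic overview

1. Fischerin (30) ⇐ N‑hydroxylation of the NH‑pyridone 27 ⇐ one‑pot fluoride removal of all silicon protecting groups from ketone 26.
2. Key C–C bond, pyridine C3–C(=O): Pd‑catalysed C‑arylation of the N‑tert‑butylhydrazone 23 of the decalin aldehyde (an acyl‑anion equivalent) with 3‑bromopyridine 12. The former CHO carbon and the C–Br carbon are both electrophilic in their native state.
3. 12 ⇐ aryllithium + quinone monoketal 4 (cyclohexane ring bought in); CuH desymmetrisation sets C1′ (carbinol carbon bearing the pyridyl group); epoxidation anti to the C1′ oxygen and hydride delivery anti to the epoxide set C2′/C3′ (epoxide) and C4′ (CHOH).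
4. 23 ⇐ cis‑decalin from a catalytic asymmetric endo intramolecular Diels–Alder reaction of (Z)‑trienoate 19, then C1 epimerisation; 19 ⇐ sorbyl acetate + C4 Grignard reagent + Still–Gennari olefination.
5. Ring order: pyridine (bought, 1) → cyclohexane (bought, 4; functionalised in steps 3–6) → both decalin rings at once (step 9, separate branch) → union (step 12); no ring is formed after the union.

Assumption: the absolute sense of the two catalyst‑controlled steps (4 and 9) is taken to follow the ligand/catalyst antipode written; if either gives the mirror‑image sense, the enantiomeric ligand/catalyst is used with nothing else changed.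

## Route

Step 1
Reactants: 1 3‑bromo‑2,4‑dichloropyridine
Product: 2 3‑bromo‑2,4‑bis[2‑(trimethylsilyl)ethoxy]pyridine
Conditions: Me3SiCH2CH2OH (2.3 equiv), NaH, THF, 0 → 50 °C
Reagents that add atoms: 2‑(trimethylsilyl)ethanol C[Si](C)(C)CCO
Why: Double SNAr in which the 4‑chloride and then the 2‑chloride are displaced by the alkoxide (the 3‑bromide is not activated), installing two fluoride‑labile ethers that later unmask the 4‑hydroxy‑2‑pyridone without acid.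

Step 2
Reactants: 2 3‑bromo‑2,4‑bis[2‑(trimethylsilyl)ethoxy]pyridine
Product: 3 3‑bromo‑5‑iodo‑2,4‑bis[2‑(trimethylsilyl)ethoxy]pyridine
Conditions: NIS, TFA (cat.), MeCN, 0 → 23 °C
Reagents that add atoms: N‑iodosuccinimide O=C1CCC(=O)N1I
Why: Electrophilic aromatic iodination at C5, the only free position activated by both alkoxy groups (para to the 2‑OR, ortho to the 4‑OR).

Step 3
Reactants: 3 3‑bromo‑5‑iodo‑2,4‑bis[2‑(trimethylsilyl)ethoxy]pyridine; 4 4,4‑dimethoxycyclohexa‑2,5‑dien‑1‑one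
Product: 8 4‑aryl‑4‑(triethylsilyloxy)cyclohexa‑2,5‑dien‑1‑one (aryl = 5‑bromo‑4,6‑bis[2‑(trimethylsilyl)ethoxy]pyridin‑3‑yl), via aryllithium 5 (not isolated), via lithium alkoxide 6 (not isolated), via silyl ether ketal 7 (not isolated)
Conditions: n‑BuLi, THF, −78 °C; 4; Et3SiOTf, −78 → 0 °C; then 5 % aq. oxalic acid, THF, 0 °C
Reagents that add atoms: triethylsilyl trifluoromethanesulfonate CC[Si](CC)(CC)OS(=O)(=O)C(F)(F)F; water O
Why: Iodine–lithium exchange (much faster than bromine–lithium exchange) gives the aryllithium, which adds 1,2 to the quinone monoketal carbonyl; silylation of the tertiary alkoxide and mild ketal hydrolysis give the achiral p‑quinol silyl ether, in which C1′ carries two enantiotopic enone arms.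

Step 4
Reactants: 8 4‑aryl‑4‑(triethylsilyloxy)cyclohexa‑2,5‑dien‑1‑one
Product: 9 (4R)‑4‑aryl‑4‑(triethylsilyloxy)cyclohex‑2‑en‑1‑one
Conditions: Cu(OAc)2 (5 mol %), (R)‑DTBM‑SEGPHOS (5.5 mol %), (EtO)2MeSiH (1.1 equiv), t‑BuOH (1.1 equiv), toluene, −40 → −20 °C
Reagents that add atoms: none
Why: Enantioselective desymmetrising CuH conjugate reduction of a 4,4‑disubstituted cyclohexadienone, in which the chiral Cu–H reduces only one enantiotopic enone arm and so fixes the quaternary carbinol centre C1′, while the slower reduction of the remaining (mismatched) enone limits over‑reduction.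

Step 5
Reactants: 9 (4R)‑4‑aryl‑4‑(triethylsilyloxy)cyclohex‑2‑en‑1‑one
Product: 10 (1S,5S,6R)‑5‑aryl‑5‑(triethylsilyloxy)‑7‑oxabicyclo[4.1.0]heptan‑2‑one
Conditions: t‑BuOOH, DBU, CH2Cl2, 0 → 23 °C
Reagents that add atoms: tert‑butyl hydroperoxide CC(C)(C)OO
Why: Weitz–Scheffer nucleophilic epoxidation in which the peroxide adds axially to the enone β‑carbon anti to the pseudo‑axial OSiEt3 group (aryl pseudo‑equatorial, no free OH to direct syn delivery), so the epoxide forms trans to the C1′ oxygen and cis to the pyridyl group.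

Step 6
Reactants: 10 (1S,5S,6R)‑5‑aryl‑5‑(triethylsilyloxy)‑7‑oxabicyclo[4.1.0]heptan‑2‑one
Product: 12 3‑bromo‑5‑[(1R,2S,5R,6S)‑2,5‑bis(triethylsilyloxy)‑7‑oxabicyclo[4.1.0]heptan‑2‑yl]‑2,4‑bis[2‑(trimethylsilyl)ethoxy]pyridine, via lithium alkoxide 11 (not isolated)
Conditions: L‑Selectride, THF, −78 °C; then Et3SiOTf, −78 → 0 °C
Reagents that add atoms: triethylsilyl trifluoromethanesulfonate CC[Si](CC)(CC)OS(=O)(=O)C(F)(F)F
Why: Diastereoselective ketone reduction in which the bulky hydride attacks from the face opposite the epoxide oxygen to give the cis‑epoxy alkoxide (C4′ set), which is silylated in the same flask so that no free hydroxyl is present in the basic cross‑coupling.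

Step 7
Reactants: 13 (2E,4E)‑hexa‑2,4‑dien‑1‑yl acetate; 14 2‑(3‑chloropropyl)‑1,3‑dioxolane
Product: 17 (6E,8E)‑deca‑6,8‑dienal, via Grignard reagent 15 (not isolated), via dienyl dioxolane 16 (not isolated)
Conditions: 14, Mg, THF, reflux; 13, Li2CuCl4 (3 mol %), THF, −20 → 0 °C; then 2 M aq. HCl, THF, 23 °C
Reagents that add atoms: water O
Why: Copper‑catalysed Grignard–allylic acetate coupling with α‑substitution and retention of the (E,E)‑diene, followed by acid hydrolysis of the dioxolane in the work‑up.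

Step 8
Reactants: 17 (6E,8E)‑deca‑6,8‑dienal; 18 methyl 2‑[bis(2,2,2‑trifluoroethoxy)phosphoryl]acetate
Product: 19 methyl (2Z,8E,10E)‑dodeca‑2,8,10‑trienoate
Conditions: KHMDS, 18‑crown‑6, THF, −78 °C
Reagents that add atoms: none
Why: Still–Gennari olefination, whose electron‑poor phosphonate gives kinetic (Z)‑selectivity (typically >10:1) with aliphatic aldehydes and so delivers the (Z)‑dienophile.

Step 9
Reactants: 19 methyl (2Z,8E,10E)‑dodeca‑2,8,10‑trienoate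
Product: 21 methyl (1R,2S,4aR,8aR)‑2‑methyl‑1,2,4a,5,6,7,8,8a‑octahydronaphthalene‑1‑carboxylate, via all‑cis ester 20 (not isolated)
Conditions: (S)‑o‑tolyl‑CBS oxazaborolidine·Tf2NH (20 mol %), CH2Cl2, −20 → 23 °C; then NaOMe (0.3 equiv), MeOH, 23 °C
Reagents that add atoms: none
Why: Proposed new method: a chiral oxazaborolidinium Lewis acid binds the ester carbonyl and enforces the ester‑endo intramolecular Diels–Alder transition state, which for a (Z)‑dienophile is also the tether‑endo one, so the (E,E)‑diene gives the cis‑fused all‑cis adduct 20 with C2, C4a and C8a set by catalyst shielding of one enoate face (closest known reactions: oxazaborolidinium‑catalysed enantioselective intramolecular Diels–Alder reactions of (E)‑trienals and trienoates, and cis‑selective cyclisations of (Z)‑2,8,10‑trienoates), after which methoxide epimerises C1 to the equatorial trans,trans ester 21.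

Step 10
Reactants: 21 methyl (1R,2S,4aR,8aR)‑2‑methyl‑1,2,4a,5,6,7,8,8a‑octahydronaphthalene‑1‑carboxylate
Product: 22 (1R,2S,4aR,8aR)‑2‑methyl‑1,2,4a,5,6,7,8,8a‑octahydronaphthalene‑1‑carbaldehyde
Conditions: DIBAL‑H (1.1 equiv), CH2Cl2, −78 °C; aq. Rochelle salt
Reagents that add atoms: none
Why: Low‑temperature DIBAL‑H partial reduction of the hindered ester stops at the aluminium hemiacetal and releases the aldehyde on work‑up; C1 is already the thermodynamic epimer, so enolisation is harmless.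

Step 11
Reactants: 22 (1R,2S,4aR,8aR)‑2‑methyl‑1,2,4a,5,6,7,8,8a‑octahydronaphthalene‑1‑carbaldehyde
Product: 23 (E)‑N‑tert‑butylhydrazone of 22
Conditions: t‑BuNHNH2·HCl, NaOAc, EtOH, 23 °C
Reagents that add atoms: tert‑butylhydrazine hydrochloride CC(C)(C)NN.Cl
Why: Hydrazone condensation gives the N‑tert‑butylhydrazone, the acyl‑anion equivalent for the coupling, without touching any stereocentre.

Step 12
Reactants: 12 3‑bromo‑5‑[(1R,2S,5R,6S)‑2,5‑bis(triethylsilyloxy)‑7‑oxabicyclo[4.1.0]heptan‑2‑yl]‑2,4‑bis[2‑(trimethylsilyl)ethoxy]pyridine; 23 (E)‑N‑tert‑butylhydrazone of 22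
Product: 26 fully protected decalinyl pyridyl ketone, via azo compound 24 (not isolated), via hydrazone 25 (not isolated)
Conditions: Pd2(dba)3 (2.5 mol %), DPEphos (6 mol %), NaOt‑Bu (1.4 equiv), toluene, 80 °C; then 10 % aq. oxalic acid, THF, 23 °C
Reagents that add atoms: water O
Why: Hartwig‑type Pd‑catalysed C‑arylation of the hydrazone aza‑allyl anion (acyl‑anion equivalent) with the aryl bromide joins the former aldehyde carbon to the C3–Br carbon; the tert‑butyl group blocks N‑arylation, the azo compound tautomerises to the ketone hydrazone, and mild hydrolysis gives the ketone with C1 (α to C=N and then C=O) remaining in its more stable trans,trans configuration.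

Step 13
Reactants: 26 fully protected decalinyl pyridyl ketone
Product: 27 N‑deoxyfischerin (4‑hydroxy‑2(1H)‑pyridone)
Conditions: TBAF/AcOH (1:1, 8 equiv), THF–DMF, 23 → 45 °C
Reagents that add atoms: none
Why: Fluoride‑mediated desilylation cleaves both triethylsilyl ethers and triggers β‑elimination of both 2‑(trimethylsilyl)ethyl ethers (ethylene + Me3SiF), unveiling the 4‑hydroxy‑2‑pyridone under acetic‑acid‑buffered conditions that avoid alkoxide‑induced Payne rearrangement of the trans‑epoxy tertiary alcohol; no stereocentre is touched.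

Step 14
Reactants: 27 N‑deoxyfischerin (4‑hydroxy‑2(1H)‑pyridone)
Product: 30 fischerin, via persilylated pyridine 28 (not isolated), via silylated N‑oxide 29 (not isolated)
Conditions: BSA (excess), MeCN, 60 °C; then MoO5·py·HMPA (1.5 equiv), CH2Cl2, 23 °C; then aq. Na4EDTA, MeOH
Reagents that add atoms: oxodiperoxymolybdenum(pyridine)(hexamethylphosphoramide) O=[Mo]12(OO1)OO2.c1ccncc1.CN(C)P(=O)(N(C)C)N(C)C
Why: Sammes‑type N‑hydroxylation in which persilylation gives the 2‑silyloxypyridine, whose ring nitrogen is oxidised by the electrophilic peroxomolybdenum reagent (established for 3‑acyl‑4‑hydroxy‑5‑substituted 2‑pyridones) faster than the isolated cyclohexene is epoxidised, and aqueous EDTA work‑up strips all silyl groups to give the 1‑hydroxy‑2‑pyridone.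

## Compound list

1 | 3‑bromo‑2,4‑dichloropyridine | Brc1c(Cl)ccnc1Cl | starting material
2 | 3‑bromo‑2,4‑bis[2‑(trimethylsilyl)ethoxy]pyridine | Brc1c(OCC[Si](C)(C)C)ccnc1OCC[Si](C)(C)C | intermediate
3 | 3‑bromo‑5‑iodo‑2,4‑bis[2‑(trimethylsilyl)ethoxy]pyridine | Brc1c(OCC[Si](C)(C)C)c(I)cnc1OCC[Si](C)(C)C | intermediate
4 | 4,4‑dimethoxycyclohexa‑2,5‑dien‑1‑one (p‑benzoquinone dimethyl monoketal) | COC1(OC)C=CC(=O)C=C1 | starting material
5 | {5‑bromo‑4,6‑bis[2‑(trimethylsilyl)ethoxy]pyridin‑3‑yl}lithium | Brc1c(OCC[Si](C)(C)C)c([Li])cnc1OCC[Si](C)(C)C | intermediate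
6 | lithium 1‑{5‑bromo‑4,6‑bis[2‑(trimethylsilyl)ethoxy]pyridin‑3‑yl}‑4,4‑dimethoxycyclohexa‑2,5‑dien‑1‑olate | Brc1c(OCC[Si](C)(C)C)c(C2(O[Li])C=CC(OC)(OC)C=C2)cnc1OCC[Si](C)(C)C | intermediate
7 | 3‑bromo‑5‑[4,4‑dimethoxy‑1‑(triethylsilyloxy)cyclohexa‑2,5‑dien‑1‑yl]‑2,4‑bis[2‑(trimethylsilyl)ethoxy]pyridine | Brc1c(OCC[Si](C)(C)C)c(C2(O[Si](CC)(CC)CC)C=CC(OC)(OC)C=C2)cnc1OCC[Si](C)(C)C | intermediate
8 | 4‑{5‑bromo‑4,6‑bis[2‑(trimethylsilyl)ethoxy]pyridin‑3‑yl}‑4‑(triethylsilyloxy)cyclohexa‑2,5‑dien‑1‑one | Brc1c(OCC[Si](C)(C)C)c(C2(O[Si](CC)(CC)CC)C=CC(=O)C=C2)cnc1OCC[Si](C)(C)C | intermediate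
9 | (4R)‑4‑{5‑bromo‑4,6‑bis[2‑(trimethylsilyl)ethoxy]pyridin‑3‑yl}‑4‑(triethylsilyloxy)cyclohex‑2‑en‑1‑one | Brc1c(OCC[Si](C)(C)C)c([C@@]2(O[Si](CC)(CC)CC)CCC(=O)C=C2)cnc1OCC[Si](C)(C)C | intermediate
10 | (1S,5S,6R)‑5‑{5‑bromo‑4,6‑bis[2‑(trimethylsilyl)ethoxy]pyridin‑3‑yl}‑5‑(triethylsilyloxy)‑7‑oxabicyclo[4.1.0]heptan‑2‑one (epoxide trans to OSiEt3, cis to pyridyl) | Brc1c(OCC[Si](C)(C)C)c([C@@]2(O[Si](CC)(CC)CC)CCC(=O)[C@H]3O[C@H]32)cnc1OCC[Si](C)(C)C | intermediate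
11 | lithium alkoxide of the cis‑epoxy alcohol from 10 (O–Li cis to the epoxide, trans to the tertiary OSiEt3) | Brc1c(OCC[Si](C)(C)C)c([C@@]2(O[Si](CC)(CC)CC)CC[C@@H](O[Li])[C@H]3O[C@H]32)cnc1OCC[Si](C)(C)C | intermediate
12 | 3‑bromo‑5‑[(1R,2S,5R,6S)‑2,5‑bis(triethylsilyloxy)‑7‑oxabicyclo[4.1.0]heptan‑2‑yl]‑2,4‑bis[2‑(trimethylsilyl)ethoxy]pyridine | Brc1c(OCC[Si](C)(C)C)c([C@@]2(O[Si](CC)(CC)CC)CC[C@@H](O[Si](CC)(CC)CC)[C@H]3O[C@H]32)cnc1OCC[Si](C)(C)C | intermediate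
13 | (2E,4E)‑hexa‑2,4‑dien‑1‑yl acetate (sorbyl acetate) | C/C=C/C=C/COC(C)=O | starting material
14 | 2‑(3‑chloropropyl)‑1,3‑dioxolane | ClCCCC1OCCO1 | starting material
15 | [3‑(1,3‑dioxolan‑2‑yl)propyl]magnesium chloride | Cl[Mg]CCCC1OCCO1 | intermediate
16 | 2‑[(5E,7E)‑nona‑5,7‑dien‑1‑yl]‑1,3‑dioxolane | C/C=C/C=C/CCCCC1OCCO1 | intermediate
17 | (6E,8E)‑deca‑6,8‑dienal | C/C=C/C=C/CCCCC=O | intermediate
18 | methyl 2‑[bis(2,2,2‑trifluoroethoxy)phosphoryl]acetate | COC(=O)CP(=O)(OCC(F)(F)F)OCC(F)(F)F | starting material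
19 | methyl (2Z,8E,10E)‑dodeca‑2,8,10‑trienoate | C/C=C/C=C/CCCC/C=C\C(=O)OC | intermediate
20 | methyl (1S,2S,4aR,8aR)‑2‑methyl‑1,2,4a,5,6,7,8,8a‑octahydronaphthalene‑1‑carboxylate (cis‑fused, all‑cis) | C[C@H]1C=C[C@H]2CCCC[C@H]2[C@H]1C(=O)OC | intermediate
21 | methyl (1R,2S,4aR,8aR)‑2‑methyl‑1,2,4a,5,6,7,8,8a‑octahydronaphthalene‑1‑carboxylate (cis‑fused; ester trans to both the 2‑methyl group and C8) | C[C@H]1C=C[C@H]2CCCC[C@H]2[C@@H]1C(=O)OC | intermediate
22 | (1R,2S,4aR,8aR)‑2‑methyl‑1,2,4a,5,6,7,8,8a‑octahydronaphthalene‑1‑carbaldehyde | C[C@H]1C=C[C@H]2CCCC[C@H]2[C@@H]1C=O | intermediate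
23 | (E)‑1‑tert‑butyl‑2‑{[(1R,2S,4aR,8aR)‑2‑methyl‑1,2,4a,5,6,7,8,8a‑octahydronaphthalen‑1‑yl]methylidene}hydrazine | C[C@H]1C=C[C@H]2CCCC[C@H]2[C@@H]1/C=N/NC(C)(C)C | intermediate
24 | azo tautomer: tert‑butyl{[(1R,2S,4aR,8aR)‑2‑methyl‑octahydronaphthalen‑1‑yl](pyridin‑3‑yl)methyl}diazene, pyridyl as in 26 (new CH centre unassigned) | C[C@H]1C=C[C@H]2CCCC[C@H]2[C@@H]1C(N=NC(C)(C)C)c1c(OCC[Si](C)(C)C)c([C@@]2(O[Si](CC)(CC)CC)CC[C@@H](O[Si](CC)(CC)CC)[C@H]3O[C@H]32)cnc1OCC[Si](C)(C)C | intermediate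
25 | N‑tert‑butylhydrazone of ketone 26 | C[C@H]1C=C[C@H]2CCCC[C@H]2[C@@H]1C(=NNC(C)(C)C)c1c(OCC[Si](C)(C)C)c([C@@]2(O[Si](CC)(CC)CC)CC[C@@H](O[Si](CC)(CC)CC)[C@H]3O[C@H]32)cnc1OCC[Si](C)(C)C | intermediate
26 | [(1R,2S,4aR,8aR)‑2‑methyl‑1,2,4a,5,6,7,8,8a‑octahydronaphthalen‑1‑yl]{5‑[(1R,2S,5R,6S)‑2,5‑bis(triethylsilyloxy)‑7‑oxabicyclo[4.1.0]heptan‑2‑yl]‑2,4‑bis[2‑(trimethylsilyl)ethoxy]pyridin‑3‑yl}methanone | C[C@H]1C=C[C@H]2CCCC[C@H]2[C@@H]1C(=O)c1c(OCC[Si](C)(C)C)c([C@@]2(O[Si](CC)(CC)CC)CC[C@@H](O[Si](CC)(CC)CC)[C@H]3O[C@H]32)cnc1OCC[Si](C)(C)C | intermediate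
27 | N‑deoxyfischerin: 5‑[(1R,2S,5R,6R)‑2,5‑dihydroxy‑7‑oxabicyclo[4.1.0]heptan‑2‑yl]‑4‑hydroxy‑3‑{[(1R,2S,4aR,8aR)‑2‑methyl‑1,2,4a,5,6,7,8,8a‑octahydronaphthalen‑1‑yl]carbonyl}pyridin‑2(1H)‑one | C[C@H]1C=C[C@H]2CCCC[C@H]2[C@@H]1C(=O)c1c(O)c([C@@]2(O)CC[C@@H](O)[C@H]3O[C@H]32)c[nH]c1=O | intermediate
28 | tetrakis(trimethylsilyl) derivative of 27 (2‑ and 4‑pyridyl O‑SiMe3, both alcohol O‑SiMe3) | C[C@H]1C=C[C@H]2CCCC[C@H]2[C@@H]1C(=O)c1c(O[Si](C)(C)C)c([C@@]2(O[Si](C)(C)C)CC[C@@H](O[Si](C)(C)C)[C@H]3O[C@H]32)cnc1O[Si](C)(C)C | intermediate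
29 | pyridine N‑oxide of 28 | C[C@H]1C=C[C@H]2CCCC[C@H]2[C@@H]1C(=O)c1c(O[Si](C)(C)C)c([C@@]2(O[Si](C)(C)C)CC[C@@H](O[Si](C)(C)C)[C@H]3O[C@H]32)c[n+]([O-])c1O[Si](C)(C)C | intermediate
30 | fischerin: 5‑[(1R,2S,5R,6R)‑2,5‑dihydroxy‑7‑oxabicyclo[4.1.0]heptan‑2‑yl]‑1,4‑dihydroxy‑3‑{[(1R,2S,4aR,8aR)‑2‑methyl‑1,2,4a,5,6,7,8,8a‑octahydronaphthalen‑1‑yl]carbonyl}pyridin‑2(1H)‑one | C[C@H]1C=C[C@H]2CCCC[C@H]2[C@@H]1C(=O)c1c(O)c([C@@]2(O)CC[C@@H](O)[C@H]3O[C@H]32)cn(O)c1=O | target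

## Step count and risks

Total step count: 14. Longest linear sequence: 9 steps (steps 1–6, then 12–14). The decalin branch (steps 7–11, 5 steps) joins at step 12.

The three steps most likely to fail:

Step 9 (highest risk). There is no precedent for a (Z)‑trienoate with this catalyst. The risks are low conversion, Z→E leakage to trans‑fused material, and weak or opposite facial selectivity. The fallback sets out from 19 and comes back at 21, replacing the monodentate ester by a two‑point‑binding template. Saponification of 19 (LiOH, THF/H2O) gives (2Z,8E,10E)‑dodeca‑2,8,10‑trienoic acid F1. DCC/DMAP coupling with oxazolidin‑2‑one gives the Z‑imide 3‑[(2Z,8E,10E)‑dodeca‑2,8,10‑trienoyl]‑1,3‑oxazolidin‑2‑one F2. Cyclisation with [Cu((S,S)‑t‑Bu‑box)](SbF6)2 in CH2Cl2 (square‑planar chelate, non‑nucleophilic counter‑ion so the Z geometry holds, endo mode gives cis fusion) gives the all‑cis decalin imide F3. NaOMe/MeOH then removes the oxazolidinone and epimerises C1, giving 21 through 20.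

Step 12. The di‑ortho‑alkoxy heteroaryl bromide and the α‑branched hydrazone are both hindered. Slow oxidative addition, N‑arylation or hydrodebromination may dominate, and the hindered ketone hydrazone may hydrolyse slowly. The fallback sets out from 12 and aldehyde 22 and comes back at 26, joining the same two carbons with normal polarity. Bromine–lithium exchange on 12 (n‑BuLi, THF, −78 °C) gives the 3‑pyridyllithium F4. Its addition to 22 gives the secondary alcohol F5 as carbinol epimers. Dess–Martin oxidation gives 26.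

Step 14. The late N‑hydroxylation is typically modest in yield, and incomplete silylation or slow epoxidation of the decalin alkene could erode it further. The fallback sets out from 12 and comes back at 30, installing the N–O bond before any alkene is present. mCPBA (CH2Cl2, 23 °C) converts 12 into the pyridine N‑oxide F6. C‑arylation of 23 with F6 under the step‑12 conditions gives, through the azo N‑oxide F7 and the hydrazone N‑oxide F8, the ketone N‑oxide F9. Buffered TBAF then removes all four silicon groups, and the 2‑(silylethoxy)pyridine N‑oxide collapses directly to the 1‑hydroxy‑2‑pyridone, i.e. 30, so steps 13 and 14 merge into one.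

Further compounds
F1 | step 9 | (2Z,8E,10E)‑dodeca‑2,8,10‑trienoic acid | C/C=C/C=C/CCCC/C=C\C(=O)O
F2 | step 9 | 3‑[(2Z,8E,10E)‑dodeca‑2,8,10‑trienoyl]‑1,3‑oxazolidin‑2‑one | C/C=C/C=C/CCCC/C=C\C(=O)N1CCOC1=O
F3 | step 9 | 3‑{[(1S,2S,4aR,8aR)‑2‑methyl‑1,2,4a,5,6,7,8,8a‑octahydronaphthalen‑1‑yl]carbonyl}‑1,3‑oxazolidin‑2‑one (all‑cis) | C[C@H]1C=C[C@H]2CCCC[C@H]2[C@H]1C(=O)N1CCOC1=O
F4 | step 12 | {5‑[(1R,2S,5R,6S)‑2,5‑bis(triethylsilyloxy)‑7‑oxabicyclo[4.1.0]heptan‑2‑yl]‑2,4‑bis[2‑(trimethylsilyl)ethoxy]pyridin‑3‑yl}lithium | [Li]c1c(OCC[Si](C)(C)C)c([C@@]2(O[Si](CC)(CC)CC)CC[C@@H](O[Si](CC)(CC)CC)[C@H]3O[C@H]32)cnc1OCC[Si](C)(C)C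
F5 | step 12 | secondary alcohol corresponding to ketone 26 (carbinol epimers) | C[C@H]1C=C[C@H]2CCCC[C@H]2[C@@H]1C(O)c1c(OCC[Si](C)(C)C)c([C@@]2(O[Si](CC)(CC)CC)CC[C@@H](O[Si](CC)(CC)CC)[C@H]3O[C@H]32)cnc1OCC[Si](C)(C)C
F6 | step 14 | pyridine N‑oxide of 12 | Brc1c(OCC[Si](C)(C)C)c([C@@]2(O[Si](CC)(CC)CC)CC[C@@H](O[Si](CC)(CC)CC)[C@H]3O[C@H]32)c[n+]([O-])c1OCC[Si](C)(C)C
F7 | step 14 | pyridine N‑oxide of azo compound 24 | C[C@H]1C=C[C@H]2CCCC[C@H]2[C@@H]1C(N=NC(C)(C)C)c1c(OCC[Si](C)(C)C)c([C@@]2(O[Si](CC)(CC)CC)CC[C@@H](O[Si](CC)(CC)CC)[C@H]3O[C@H]32)c[n+]([O-])c1OCC[Si](C)(C)C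
F8 | step 14 | pyridine N‑oxide of hydrazone 25 | C[C@H]1C=C[C@H]2CCCC[C@H]2[C@@H]1C(=NNC(C)(C)C)c1c(OCC[Si](C)(C)C)c([C@@]2(O[Si](CC)(CC)CC)CC[C@@H](O[Si](CC)(CC)CC)[C@H]3O[C@H]32)c[n+]([O-])c1OCC[Si](C)(C)C
F9 | step 14 | pyridine N‑oxide of ketone 26 | C[C@H]1C=C[C@H]2CCCC[C@H]2[C@@H]1C(=O)c1c(OCC[Si](C)(C)C)c([C@@]2(O[Si](CC)(CC)CC)CC[C@@H](O[Si](CC)(CC)CC)[C@H]3O[C@H]32)c[n+]([O-])c1OCC[Si](C)(C)C
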